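The route rests on cutting the bond between chain carbon C1′ and ring carbon C6 of the toluhydroquinone. The key step copies biosynthetic aromatic prenylation: the sodium phenoxide of O4-silylated methylhydroquinone is C-alkylated at its ortho carbon by the complete C20 allylic bromide, passing through a cyclohexadienone that rearomatises. It exploits the C1–OH flanked by C2–CH3 and C6–H, with C4 oxygenated: C6 is the only ortho or para carbon able to return to a phenol. The bromide already carries the furan, the E-alkenes and the silylated (S)-carbinol. It comes from geranyl acetate through selenium dioxide oxidation, furyl-lithium coupling and an enantioselective vinylogous aldol reaction. Fluoride then frees all three hydroxyls.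

Key step: step 11

Assumption: the (S,S) antipode of the bisphosphoramide catalyst in step 6 is taken to direct the dienolate to the Si face of the aldehyde (Re-face attack being assumed for the (R,R) catalyst); should the sense be the reverse, the other antipode is used.

Step 1
Reactants: 1 geranyl acetate
Product: 2 (2E,6E)-8-hydroxy-3,7-dimethylocta-2,6-dien-1-yl acetate
Conditions: SeO2 (0.2 equiv), t-BuOOH (70% aq., 3 equiv), salicylic acid (0.1 equiv), CH2Cl2, rt
Reagents that add atoms: tert-butyl hydroperoxide, CC(C)(C)OO (oxygen atom, relayed through catalytic selenium dioxide, O=[Se]=O)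
Why: Catalytic SeO2 allylic oxidation (ene reaction, then [2,3]-sigmatropic shift) should hydroxylate the (E)-methyl group of the electron-richer terminal alkene, the 2,3-alkene being deactivated by the allylic acetate.

Step 2
Reactants: 2 (2E,6E)-8-hydroxy-3,7-dimethylocta-2,6-dien-1-yl acetate
Product: 3 (2E,6E)-8-bromo-3,7-dimethylocta-2,6-dien-1-yl acetate
Conditions: CBr4, PPh3, CH2Cl2, 0 °C
Reagents that add atoms: carbon tetrabromide, BrC(Br)(Br)Br
Why: In the Appel reaction bromide displaces the oxyphosphonium group of the primary allylic alcohol by SN2, which should leave both E-alkenes and the acetate intact.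

Step 3
Reactants: 3 (2E,6E)-8-bromo-3,7-dimethylocta-2,6-dien-1-yl acetate; 4 3-methylfuran
Product: 6 (2E,6E)-3,7-dimethyl-8-(4-methylfuran-2-yl)octa-2,6-dien-1-ol, via (4-methylfuran-2-yl)lithium 5 (not isolated)
Conditions: 4 (3.6 equiv), s-BuLi (3.4 equiv), THF, −78 → −40 °C; then 3, −78 → 0 °C; H2O
Reagents that add atoms: none
Why: Kinetic deprotonation of 3-methylfuran by the bulky base should occur at the unhindered α-position C5 to give 5, which displaces the primary allylic bromide by SN2 (heteroaryl-lithium alkylation) with the 6E geometry kept, while two further equivalents cleave the acetate by double addition and so release the allylic alcohol in the same flask.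

Step 4
Reactants: 6 (2E,6E)-3,7-dimethyl-8-(4-methylfuran-2-yl)octa-2,6-dien-1-ol
Product: 7 (2E,6E)-3,7-dimethyl-8-(4-methylfuran-2-yl)octa-2,6-dienal
Conditions: MnO2 (activated, excess), CH2Cl2, rt
Reagents that add atoms: none
Why: Activated MnO2 oxidises allylic alcohols selectively to enals without E/Z isomerisation and should leave the furan and the isolated alkene untouched.

Step 5
Reactants: 8 ethyl 3-methylbut-2-enoate
Product: 10 tert-butyl[(1-ethoxy-3-methylbuta-1,3-dien-1-yl)oxy]dimethylsilane, via lithium dienolate 9 (not isolated)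
Conditions: LDA, THF, −78 °C; TBSCl, DMPU, −78 °C → rt; distillation
Reagents that add atoms: tert-butyldimethylsilyl chloride, CC(C)(C)[Si](C)(C)Cl
Why: LDA removes a γ-proton of the β,β-disubstituted enoate and the lithium dienolate 9 is O-silylated, giving the silyl dienol ether needed for a vinylogous Mukaiyama aldol reaction (its ketene acetal geometry is of no consequence).

Step 6
Reactants: 7 (2E,6E)-3,7-dimethyl-8-(4-methylfuran-2-yl)octa-2,6-dienal; 10 tert-butyl[(1-ethoxy-3-methylbuta-1,3-dien-1-yl)oxy]dimethylsilane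
Product: 12 ethyl (2E,5S,6E,10E)-5-hydroxy-3,7,11-trimethyl-12-(4-methylfuran-2-yl)dodeca-2,6,10-trienoate, via trichlorosilyl ether 11 (not isolated)
Conditions: SiCl4 (1.1 equiv), (S,S)-binaphthyldiamine-derived bisphosphoramide (pentamethylene-linked, 5 mol %), i-Pr2NEt (10 mol %), CH2Cl2, −78 °C; aq. NaHCO3
Reagents that add atoms: none
Why: In this Lewis-base-activated SiCl4 vinylogous Mukaiyama aldol addition the chiral phosphoramide-bound trichlorosilyl cation binds the aldehyde and exposes only its Si face to the γ-carbon of 10 in an open transition state, which should set C5 as S, while γ-attack of the s-trans dienolate gives the 2E-3-methyl enoate.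

Step 7
Reactants: 12 ethyl (2E,5S,6E,10E)-5-hydroxy-3,7,11-trimethyl-12-(4-methylfuran-2-yl)dodeca-2,6,10-trienoate
Product: 13 ethyl (2E,5S,6E,10E)-5-[(tert-butyldimethylsilyl)oxy]-3,7,11-trimethyl-12-(4-methylfuran-2-yl)dodeca-2,6,10-trienoate
Conditions: TBSCl, imidazole, DMF, rt
Reagents that add atoms: tert-butyldimethylsilyl chloride, CC(C)(C)[Si](C)(C)Cl
Why: Standard silylation of the secondary allylic alcohol masks C5–OH for the hydride, bromination and phenoxide steps and does not touch the stereocentre.

Step 8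
Reactants: 13 ethyl (2E,5S,6E,10E)-5-[(tert-butyldimethylsilyl)oxy]-3,7,11-trimethyl-12-(4-methylfuran-2-yl)dodeca-2,6,10-trienoate
Product: 14 (2E,5S,6E,10E)-5-[(tert-butyldimethylsilyl)oxy]-3,7,11-trimethyl-12-(4-methylfuran-2-yl)dodeca-2,6,10-trien-1-ol
Conditions: DIBAL-H (2.5 equiv), CH2Cl2, −78 °C; Rochelle salt
Reagents that add atoms: none
Why: DIBAL-H reduces the α,β-unsaturated ester in a 1,2-fashion to the primary allylic alcohol at low temperature, with the 2E geometry and the silyl ether retained.

Step 9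
Reactants: 14 (2E,5S,6E,10E)-5-[(tert-butyldimethylsilyl)oxy]-3,7,11-trimethyl-12-(4-methylfuran-2-yl)dodeca-2,6,10-trien-1-ol
Product: 15 tert-butyl{[(2E,5S,6E,10E)-1-bromo-3,7,11-trimethyl-12-(4-methylfuran-2-yl)dodeca-2,6,10-trien-5-yl]oxy}dimethylsilane
Conditions: CBr4, PPh3, CH2Cl2, −20 → 0 °C; used directly
Reagents that add atoms: carbon tetrabromide, BrC(Br)(Br)Br
Why: Appel bromination of the primary allylic alcohol proceeds by SN2 displacement under near-neutral conditions that the furan and the allylic TBS ether should tolerate, and the labile bromide is used at once.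

Step 10
Reactants: 16 2-methylbenzene-1,4-diol (methylhydroquinone)
Product: 17 2-methyl-4-[(triisopropylsilyl)oxy]phenol
Conditions: TIPSCl (1.0 equiv), imidazole, DMF, 0 °C
Reagents that add atoms: triisopropylsilyl chloride, CC(C)[Si](Cl)(C(C)C)C(C)C
Why: The bulky silyl chloride should react at the unhindered O4 hydroxyl, O1 being shielded by the ortho methyl group, so that only the O1 phenol remains free to form the phenoxide.

Step 11
Reactants: 15 tert-butyl{[(2E,5S,6E,10E)-1-bromo-3,7,11-trimethyl-12-(4-methylfuran-2-yl)dodeca-2,6,10-trien-5-yl]oxy}dimethylsilane; 17 2-methyl-4-[(triisopropylsilyl)oxy]phenol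
Product: 20 2-[(2E,5S,6E,10E)-5-[(tert-butyldimethylsilyl)oxy]-3,7,11-trimethyl-12-(4-methylfuran-2-yl)dodeca-2,6,10-trien-1-yl]-6-methyl-4-[(triisopropylsilyl)oxy]phenol, via sodium phenoxide 18 (not isolated), via cyclohexadienone 19 (not isolated)
Conditions: 17 (3 equiv), NaH (2.9 equiv), toluene, rt; then 15, 0 °C → rt, Ar
Reagents that add atoms: none
Why: The sodium phenoxide 18 is an ambident dienolate that, as a tight ion-pair aggregate in toluene, has its oxygen blocked by Na+ while the cation assists departure of bromide, so the primary allylic carbon C1′ of 15 is delivered by SN2 to the ortho ring carbon C6 through a six-membered cyclic transition state. The resulting cyclohexa-2,4-dienone 19 tautomerises at once to phenol 20; the closest known reaction type is the Claisen ortho-C-allylation of alkali phenoxides in non-polar media, the laboratory counterpart of aromatic prenyl transfer. No ring is closed and no lasting stereocentre is formed (C6 of 19 is lost on enolisation), and C5′ of the chain is untouched. The step needs C- over O-alkylation, which the non-dissociating solvent, the sodium counter-ion and the excess of phenoxide should secure. It needs attack at C6 only, which the substrate secures because C2 carries the methyl group and C4 the silyloxy group, so C6 is the one ortho or para carbon that can rearomatise. It needs SN2 and not SN2′ attack, which the fully substituted C3′ of the allyl unit secures, so the 2′E geometry is kept, and the furan, the silyl ethers and the other alkenes are inert to a phenoxide.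

Step 12
Reactants: 20 2-[(2E,5S,6E,10E)-5-[(tert-butyldimethylsilyl)oxy]-3,7,11-trimethyl-12-(4-methylfuran-2-yl)dodeca-2,6,10-trien-1-yl]-6-methyl-4-[(triisopropylsilyl)oxy]phenol
Product: 21 2-[(2E,5S,6E,10E)-5-hydroxy-3,7,11-trimethyl-12-(4-methylfuran-2-yl)dodeca-2,6,10-trien-1-yl]-6-methylbenzene-1,4-diol (CNP0172089.1)
Conditions: TBAF (3 equiv), AcOH (3 equiv), THF (degassed), 0 °C → rt, Ar
Reagents that add atoms: none
Why: Fluoride cleaves the aryl TIPS ether and the secondary TBS ether through pentacoordinate silicon without affecting the stereocentre, and acetic acid buffering under argon should keep the electron-rich hydroquinone from oxidising to the quinone.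

Compound list
1 | geranyl acetate [(2E)-3,7-dimethylocta-2,6-dien-1-yl acetate] | CC(=O)OC/C=C(\C)CCC=C(C)C | starting material
2 | (2E,6E)-8-hydroxy-3,7-dimethylocta-2,6-dien-1-yl acetate | CC(=O)OC/C=C(\C)CC/C=C(\C)CO | intermediate
3 | (2E,6E)-8-bromo-3,7-dimethylocta-2,6-dien-1-yl acetate | CC(=O)OC/C=C(\C)CC/C=C(\C)CBr | intermediate
4 | 3-methylfuran | Cc1ccoc1 | starting material
5 | (4-methylfuran-2-yl)lithium | [Li]c1cc(C)co1 | intermediate (not isolated)
6 | (2E,6E)-3,7-dimethyl-8-(4-methylfuran-2-yl)octa-2,6-dien-1-ol | OC/C=C(\C)CC/C=C(\C)Cc1cc(C)co1 | intermediate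
7 | (2E,6E)-3,7-dimethyl-8-(4-methylfuran-2-yl)octa-2,6-dienal | O=C/C=C(\C)CC/C=C(\C)Cc1cc(C)co1 | intermediate
8 | ethyl 3-methylbut-2-enoate | CCOC(=O)C=C(C)C | starting material
9 | lithium 1-ethoxy-3-methylbuta-1,3-dien-1-olate | C=C(C)C=C(OCC)[O-].[Li+] | intermediate (not isolated)
10 | tert-butyl[(1-ethoxy-3-methylbuta-1,3-dien-1-yl)oxy]dimethylsilane (ketene acetal double-bond isomers, both usable) | C=C(C)C=C(OCC)O[Si](C)(C)C(C)(C)C | intermediate
11 | ethyl (2E,5S,6E,10E)-3,7,11-trimethyl-12-(4-methylfuran-2-yl)-5-[(trichlorosilyl)oxy]dodeca-2,6,10-trienoate | C/C(=C\[C@@H](O[Si](Cl)(Cl)Cl)C/C(C)=C/C(=O)OCC)CC/C=C(\C)Cc1cc(C)co1 | intermediate (not isolated)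
12 | ethyl (2E,5S,6E,10E)-5-hydroxy-3,7,11-trimethyl-12-(4-methylfuran-2-yl)dodeca-2,6,10-trienoate | C/C(=C\[C@@H](O)C/C(C)=C/C(=O)OCC)CC/C=C(\C)Cc1cc(C)co1 | intermediate
13 | ethyl (2E,5S,6E,10E)-5-[(tert-butyldimethylsilyl)oxy]-3,7,11-trimethyl-12-(4-methylfuran-2-yl)dodeca-2,6,10-trienoate | C/C(=C\[C@@H](O[Si](C)(C)C(C)(C)C)C/C(C)=C/C(=O)OCC)CC/C=C(\C)Cc1cc(C)co1 | intermediate
14 | (2E,5S,6E,10E)-5-[(tert-butyldimethylsilyl)oxy]-3,7,11-trimethyl-12-(4-methylfuran-2-yl)dodeca-2,6,10-trien-1-ol | C/C(=C\[C@@H](O[Si](C)(C)C(C)(C)C)C/C(C)=C/CO)CC/C=C(\C)Cc1cc(C)co1 | intermediate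
15 | tert-butyl{[(2E,5S,6E,10E)-1-bromo-3,7,11-trimethyl-12-(4-methylfuran-2-yl)dodeca-2,6,10-trien-5-yl]oxy}dimethylsilane | C/C(=C\[C@@H](O[Si](C)(C)C(C)(C)C)C/C(C)=C/CBr)CC/C=C(\C)Cc1cc(C)co1 | intermediate
16 | 2-methylbenzene-1,4-diol (methylhydroquinone) | Cc1cc(O)ccc1O | starting material
17 | 2-methyl-4-[(triisopropylsilyl)oxy]phenol | Cc1cc(O[Si](C(C)C)(C(C)C)C(C)C)ccc1O | intermediate
18 | sodium 2-methyl-4-[(triisopropylsilyl)oxy]phenolate | Cc1cc(O[Si](C(C)C)(C(C)C)C(C)C)ccc1[O-].[Na+] | intermediate (not isolated)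
19 | 6-[(2E,5S,6E,10E)-5-[(tert-butyldimethylsilyl)oxy]-3,7,11-trimethyl-12-(4-methylfuran-2-yl)dodeca-2,6,10-trien-1-yl]-2-methyl-4-[(triisopropylsilyl)oxy]cyclohexa-2,4-dien-1-one (both C6 epimers) | C/C(=C\[C@@H](O[Si](C)(C)C(C)(C)C)C/C(C)=C/CC1C=C(O[Si](C(C)C)(C(C)C)C(C)C)C=C(C)C1=O)CC/C=C(\C)Cc1cc(C)co1 | intermediate (not isolated)
20 | 2-[(2E,5S,6E,10E)-5-[(tert-butyldimethylsilyl)oxy]-3,7,11-trimethyl-12-(4-methylfuran-2-yl)dodeca-2,6,10-trien-1-yl]-6-methyl-4-[(triisopropylsilyl)oxy]phenol | C/C(=C\[C@@H](O[Si](C)(C)C(C)(C)C)C/C(C)=C/Cc1cc(O[Si](C(C)C)(C(C)C)C(C)C)cc(C)c1O)CC/C=C(\C)Cc1cc(C)co1 | intermediate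
21 | 2-[(2E,5S,6E,10E)-5-hydroxy-3,7,11-trimethyl-12-(4-methylfuran-2-yl)dodeca-2,6,10-trien-1-yl]-6-methylbenzene-1,4-diol | C/C(=C\[C@@H](O)C/C(C)=C/Cc1cc(O)cc(C)c1O)CC/C=C(\C)Cc1cc(C)co1 | target

Total step count: 12
Longest linear sequence: 10 steps (steps 1, 2, 3, 4, 6, 7, 8, 9, 11, 12)

Steps most likely to fail

1. Step 11. O-alkylation of the phenoxide to an aryl allyl ether, or a second alkylation of the product, may outrun ortho-C-alkylation. The fallback sets out from 17 and 15 and comes back to the route at 20. Phenol 17 is brominated ortho to the free hydroxyl (NBS, i-Pr2NH cat., CH2Cl2, 0 °C) to give 2-bromo-6-methyl-4-[(triisopropylsilyl)oxy]phenol F1. t-BuLi (3 equiv, Et2O, −78 °C) deprotonates the phenol and exchanges bromine for lithium to give lithium 2-lithio-6-methyl-4-[(triisopropylsilyl)oxy]phenolate F2. Its aryl carbanion is alkylated by 15 (−78 → 0 °C) at C6 only, and aqueous work-up gives 20. The bond is then made by halogen–metal exchange and aryllithium alkylation, not by ambident phenoxide reactivity.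

2. Step 6. Facial selectivity on the β,β-disubstituted enal may be poor, γ- or E-selectivity of the dienolate addition may erode, or the Lewis acid may attack the furan. The fallback sets out from 7 and comes back to the route at 14. Brønsted-acid-catalysed asymmetric propargylation of 7 with allenylboronic acid pinacol ester (TRIP phosphoric acid, antipode chosen for Si-face attack, toluene, 4 Å MS, −20 °C) gives (4S,5E,9E)-6,10-dimethyl-11-(4-methylfuran-2-yl)undeca-5,9-dien-1-yn-4-ol F3. TBSCl and imidazole give tert-butyl{[(4S,5E,9E)-6,10-dimethyl-11-(4-methylfuran-2-yl)undeca-5,9-dien-1-yn-4-yl]oxy}dimethylsilane F4. Zirconium-catalysed methylalumination (Me3Al, Cp2ZrCl2 cat., CH2Cl2) adds CH3 and Al syn across the alkyne to give {(1E,4S,5E,9E)-4-[(tert-butyldimethylsilyl)oxy]-2,6,10-trimethyl-11-(4-methylfuran-2-yl)undeca-1,5,9-trien-1-yl}dimethylalumane F5, which is trapped with paraformaldehyde to give 14. The stereocentre then comes from an allenylboronate addition and the 2E alkene from syn-carbometalation.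

3. Step 3. Deprotonation of 4 at C2, next to the methyl group, may compete with C5 and carry a 2,3-disubstituted furan isomer through the route. The fallback sets out from 3, with 4 replaced by commercial 3-methylfuran-2-carboxylic acid (Cc1ccoc1C(=O)O), and comes back to the route at 5. Bromination of the acid (Br2, AcOH) can only occur at the free α-position and gives 5-bromo-3-methylfuran-2-carboxylic acid F6. Copper-mediated protodecarboxylation (Cu, quinoline, heat, product distilled out) gives 2-bromo-4-methylfuran F7. Bromine–lithium exchange (t-BuLi, 2 equiv per bromide, THF, −78 °C) gives 5 regiospecifically, which is carried into step 3 with bromide 3 as before.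

Further compounds
F1 | step 11 | 2-bromo-6-methyl-4-[(triisopropylsilyl)oxy]phenol | Cc1cc(O[Si](C(C)C)(C(C)C)C(C)C)cc(Br)c1O
F2 | step 11 | lithium 2-lithio-6-methyl-4-[(triisopropylsilyl)oxy]phenolate | Cc1cc(O[Si](C(C)C)(C(C)C)C(C)C)cc([Li])c1[O-].[Li+]
F3 | step 6 | (4S,5E,9E)-6,10-dimethyl-11-(4-methylfuran-2-yl)undeca-5,9-dien-1-yn-4-ol | C/C(=C\[C@@H](O)CC#C)CC/C=C(\C)Cc1cc(C)co1
F4 | step 6 | tert-butyl{[(4S,5E,9E)-6,10-dimethyl-11-(4-methylfuran-2-yl)undeca-5,9-dien-1-yn-4-yl]oxy}dimethylsilane | C/C(=C\[C@@H](O[Si](C)(C)C(C)(C)C)CC#C)CC/C=C(\C)Cc1cc(C)co1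
F5 | step 6 | {(1E,4S,5E,9E)-4-[(tert-butyldimethylsilyl)oxy]-2,6,10-trimethyl-11-(4-methylfuran-2-yl)undeca-1,5,9-trien-1-yl}dimethylalumane | C/C(=C\[C@@H](O[Si](C)(C)C(C)(C)C)C/C(C)=C/[Al](C)C)CC/C=C(\C)Cc1cc(C)co1
F6 | step 3 | 5-bromo-3-methylfuran-2-carboxylic acid | Cc1cc(Br)oc1C(=O)O
F7 | step 3 | 2-bromo-4-methylfuran | Cc1coc(Br)c1
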